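Take a ratio: the share of the acidic substrate that is not product, over the share that is. You have to decide whether the next flask at 2.50 equiv of free base gets 3.00 equiv or 4.50 equiv of electrophile, and this ratio is what that choice moves.

| setting | delta | gamma | zeta | green | ochre | grey | amber | teal |
|---|---|---|---|---|---|---|---|---|
| acidic substrate | 0.010 M | 0.010 M | 0.015 M | 0.010 M | 0.010 M | 0.015 M | 0.010 M | 0.010 M |
| free base | 2.5 equiv | 2.5 equiv | 2.5 equiv | 1.20 equiv | 2.50 equiv | 5.00 equiv | 2.50 equiv | 2.50 equiv |
| electrophile | 0.68 equiv | 2.8 equiv | 3 equiv | 3.00 equiv | 3.00 equiv | 0.990 equiv | 0.990 equiv | 4.50 equiv |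
| remark | run made earlier | run made earlier | run made earlier |  |  |  |  |  |
| time |  |  |  | 5.0 h | 5.0 h | 5.0 h | 5.0 h | 5.0 h |

| run | time / h | product / % | acidic substrate / % |
|---|---|---|---|
| delta | 0.250 | 15.6 | 29.6 |
| delta | 0.833 | 30.4 | 25.3 |
| delta | 1.33 | 35.3 | 24.4 |
| delta | 2.00 | 39.8 | 22.6 |
| delta | 3.00 | 39.6 | 23.4 |
| delta | 4.00 | 38.7 | 24.1 |
| delta | 5.00 | 36.6 | 24.4 |
| gamma | 0.250 | 47.4 | 21.0 |
| gamma | 0.833 | 73.6 | 11.5 |
| gamma | 1.33 | 79.0 | 8.6 |
| gamma | 2.00 | 79.5 | 9.2 |
| gamma | 3.00 | 79.1 | 9.9 |
| gamma | 4.00 | 79.6 | 9.0 |
| gamma | 5.00 | 79.6 | 10.2 |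
| zeta | 0.417 | 73.5 | 11.0 |
| zeta | 1.33 | 86.8 | 6.9 |
| zeta | 2.50 | 85.3 | 6.9 |
| zeta | 4.00 | 85.8 | 4.8 |
| zeta | 5.00 | 85.4 | 7.6 |

(scatter of a reading: 1 percentage point)

- what was read earlier has a scatter of 1 percentage point, one standard deviation

* ranking by amount of product, in percent of the acidic substrate charged, from high to low, at 5.0 h (green / ochre / grey / amber / teal)
* the amount of product, in percent of the acidic substrate charged of the flask you put first, at 5.0 h
* the amount of product, in percent of the acidic substrate charged of the flask you put last, at 5.0 h

Gamma reads 79.5% at 2.00 h and 79.6% at 5.00 h, a change inside the scatter of 1 percentage point, so for a flask like gamma the choice is about the charge and not the clock. Delta's late readings run from 39.8% down to 36.6% and average 38.7%. If electrophile goes into product and nowhere else, 0.293 equiv of it is unspent in delta, so delta stops short of what its electrophile allows; I read a balance, and reckon with the fraction left.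

Gamma's late average is 79.4%, and its ratio times its free electrophile in mol per litre comes to 0.00519 M. Call that product of ratio and free electrophile the holding number, an apparent dissociation constant of the product. Zeta, at 0.015 M, averages 85.8% and gives 0.00531 M. Delta gives 0.00465 M, which is lower.

All three runs had 2.5 equiv of free base, so I do not carry the number to green or grey. Solving it for the yield, a quadratic, I get 80.9% for ochre and 87.5% for teal. With delta's number, amber gets 50.9%. The extra 1.50 equiv buys 6.6 points, and I would charge it.

The forecast ranks teal > ochre > green > grey > amber, with teal at 88% (84% to 92%) and amber at 49% (44% to 53%), holding that “the yield is set by the race between the two paths”. That picture differs from my balance, and the placing of green and grey is the forecast's, not mine.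

The order came out as teal > ochre > green > grey > amber, with teal at 87.4% and amber at 50.6%.

    acidic substrate + free base ⇌ protonated base + anion, settled at all times (K = 0.730)
    electrophile + anion ⇌ product (K = 350 L mol⁻¹, k = 180 L mol⁻¹ h⁻¹)

Teal still held 81% of its electrophile at 5.00 h, and its yield puts the holding number at 0.00523 M. With gamma's holding number, teal's recipe at 2.70 equiv of electrophile reckons to 78.7%, and that neighbour flask stands at 79.0%, with 71% of its electrophile left.

The readings come from a simulation from invented constants, and the scatter is random.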